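Add D and L at each reading: the sum is the Q that has reacted, short of whatever has gone on to J.

| setting | violet | amber | teal | gamma | beta | eta |
|---|---|---|---|---|---|---|
| Q | 0.028 M | 0.044 M | 0.020 M | 0.020 M | 0.020 M | 0.020 M |
| X | 2 equiv | 2 equiv | 4 equiv | 2.00 equiv | 2.00 equiv | 2.00 equiv |
| temperature | 58 °C | 74 °C | 58 °C | 65 °C | 50 °C | 80 °C |
| remark | run made earlier | run made earlier | run made earlier |  |  |  |
| time |  |  |  | 30 min | 30 min | 30 min |

| run | time / min | D / % | L / % |
|---|---|---|---|
| violet | 5.00 | 17.3 | 1.5 |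
| violet | 10.0 | 27.5 | 5.6 |
| violet | 15.0 | 35.2 | 8.4 |
| violet | 20.0 | 41.2 | 11.9 |
| violet | 25.0 | 43.8 | 18.2 |
| amber | 3.00 | 32.4 | 10.2 |
| amber | 6.00 | 44.0 | 21.1 |
| amber | 10.0 | 46.8 | 33.8 |
| amber | 12.0 | 46.1 | 38.0 |
| amber | 15.0 | 47.3 | 43.0 |
| teal | 2.00 | 7.8 | 0.1 |
| teal | 4.00 | 13.3 | 1.5 |
| teal | 6.00 | 17.0 | 3.3 |
| teal | 12.0 | 28.5 | 6.0 |
| teal | 25.0 | 41.7 | 15.5 |

(readings scatter by 1 percentage point)

- for L the E are counted in
- as a solid, counted per litre of solution: E
- what may be going on: X + D <-> L; Q -> D; 2 X -> G; E <-> L; X + L -> J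

* which flask leads in amount of D, in percent of the Q charged ("all alike" within 1.5 percentage points) (gamma / beta / eta / all alike)
* how much D is there at the end, in percent of the Q charged: gamma
* how much D is there at the end, in percent of the Q charged: beta
* how much D is there at the end, in percent of the Q charged: eta

I read the tables and go round twice. First I ask how much Q has reacted. Taking the sum as a first-order loss of Q, violet at 25.0 min gives k = 0.0387 min⁻¹, and amber at 6.00 min gives 0.175 min⁻¹. A straight line of ln k against temperature gives 0.0182 min⁻¹ for beta, 0.0750 min⁻¹ for gamma and 0.309 min⁻¹ for eta. Beta and eta lie outside the temperatures of these runs. Over 30 min the conversion f is 42.0%, 89.5% and >99.9%.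

But f is not D, so I go round again. I set column L against column D in the last rows. The share L/(D + L) is 29.4% in violet, with cX charged at 0.0560 M. In amber it is 47.6%, with cX at 0.0880 M. Dividing gives 5.24 M⁻¹ and 5.41 M⁻¹. Their mean is s = 5.33 M⁻¹, the L share per molar of X charged. Teal reads 3.39 M⁻¹, lower than both, so s is a rough reading.

The new flasks charge cX at 0.0400 M, so the share is 21.3%. Taking that share off f, I expect D of 33.1% in beta, 70.4% in gamma and 78.7% in eta. I put eta first.

The forecast puts gamma first, with 62% in gamma, 35% in beta and 50% in eta. For eta it writes: “helped by reversal and X loss, though this is uncertain”. There it parts from my reckoning.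

The flasks give 63.2% in gamma, 34.0% in beta and 71.7% in eta, so eta leads.

    X + D ⇌ L (K = 11.0 M⁻¹, k = 0.640 M⁻¹ min⁻¹, Ea = 64.0 kJ mol⁻¹, ΔH = −3.00 kJ mol⁻¹)
    Q → D (k = 0.0180 min⁻¹, Ea = 92.0 kJ mol⁻¹)
    2 X → G (k = 0.120 M⁻¹ min⁻¹, Ea = 78.0 kJ mol⁻¹)
    E ⇌ L, rate k4*(cs4 - [L]) while solid is left; crystals form when [L] > cs4 (solubility = 1.40 mM, k = 7.00 min⁻¹)
    X + L → J (k = 0.770 M⁻¹ min⁻¹, Ea = 52.0 kJ mol⁻¹)
    (constants at 50 °C)

In gamma at 7.44 min, D is made 3.89 times faster than it is used up, each step taken net, and at 30.0 min still 1.26 times, with Q at 8.49%. In eta, Q is at 0.708% by 15.0 min, and from then to 30.0 min D goes from 66.4% to 71.7% while L goes from 25.5% to 17.1%. Against my 21.3%, the L share at 30.0 min stands at 25.0% in gamma and 19.3% in eta. For a neighbour of gamma charged with 0.500 equiv of X, s gives D of 84.7%, and that flask holds 84.7%.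

The earlier runs and the new flask were computed with constants of no real substance, noise included.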